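**Retrosynthetic overview**
- The target is a trans-3,4-disubstituted tetrahydrofuran (ring O–C9–C8–C8′–C9′, lignan numbering) carrying two aryl carbinols, (7S,8R,8′R,7′R). The strategy rests on one feature: the segment O–C9′H2–C8′H–C7′H(OH)Ar is a (2S,3S)-3-arylglycidol opened at C8′ with inversion, and C9–C8–C7(=O)Ar is an aryl vinyl ketone.
- Key disconnection: O–C9 (oxa-Michael) and C8–C8′ (enolate opening of the epoxide) are made in one flask. This closes the only ring and frees the C7′ hydroxyl.
- The C7 carbinol comes from Felkin–Anh reduction of the C7 ketone; the two phenols are unmasked last.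
- Both partners derive from O-tosylvanillin: the epoxy alcohol by olefination, reduction and Sharpless epoxidation, the enone by vinyl Grignard addition and oxidation.

Key step: step 7

Remark on the chemistry: both phenols are carried as p-toluenesulfonates. An aryl methanesulfonate would give the same electron-withdrawing stabilisation of the benzylic epoxide, but its S–CH3 hydrogens are acidic enough for the alkoxide and enolate bases of step 7 to trigger sulfene loss of the phenoxide. Ar below means 3-methoxy-4-(tosyloxy)phenyl.

Step 1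
Reactants: 1 vanillin
Product: 2 4-formyl-2-methoxyphenyl 4-methylbenzenesulfonate
Conditions: TsCl (1.1 equiv), Et3N, DMAP (cat.), CH2Cl2, 0 °C to rt
Reagents that add atoms: p-toluenesulfonyl chloride, Cc1ccc(cc1)S(Cl)(=O)=O
Why: Sulfonylation of the phenol gives an electron-withdrawing protecting group without acidic α-hydrogens that should survive the organometallic, hydride and enolate reagents that follow.

Step 2
Reactants: 2 4-formyl-2-methoxyphenyl 4-methylbenzenesulfonate; 3 triethyl phosphonoacetate
Product: 4 ethyl (E)-3-[3-methoxy-4-(tosyloxy)phenyl]prop-2-enoate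
Conditions: LiCl, DBU, MeCN, rt
Reagents that add atoms: none
Why: Horner–Wadsworth–Emmons olefination under Masamune–Roush conditions should give the (E)-cinnamate with a base too weak to attack the aryl sulfonate.

Step 3
Reactants: 4 ethyl (E)-3-[3-methoxy-4-(tosyloxy)phenyl]prop-2-enoate
Product: 5 (E)-3-[3-methoxy-4-(tosyloxy)phenyl]prop-2-en-1-ol
Conditions: i-Bu2AlH (2.3 equiv), CH2Cl2, −78 °C; aqueous Rochelle salt
Reagents that add atoms: none
Why: 1,2-Reduction of the conjugated ester by the aluminium hydride gives the allylic alcohol, and aryl sulfonates are inert to the reagent at −78 °C.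

Step 4
Reactants: 5 (E)-3-[3-methoxy-4-(tosyloxy)phenyl]prop-2-en-1-ol
Product: 6 [(2S,3S)-3-[3-methoxy-4-(tosyloxy)phenyl]oxiran-2-yl]methanol
Conditions: Ti(OiPr)4 (10 mol %), L-(+)-diethyl tartrate (12 mol %), t-BuOOH (2 equiv), 4 Å molecular sieves, CH2Cl2, −20 °C
Reagents that add atoms: tert-butyl hydroperoxide, CC(C)(C)OO
Why: Sharpless asymmetric epoxidation with the L-(+)-tartrate delivers oxygen to the face of the (E)-allylic alcohol that gives the (2S,3S)-epoxide, which fixes C7′ and (for later inversion) C8′; the electron-poor aryl ring should keep the benzylic epoxide from ionising.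

Step 5
Reactants: 2 4-formyl-2-methoxyphenyl 4-methylbenzenesulfonate; 7 vinylmagnesium bromide
Product: 8 4-(1-hydroxyprop-2-en-1-yl)-2-methoxyphenyl 4-methylbenzenesulfonate (racemic)
Conditions: THF, −78 °C; NH4Cl (aq)
Reagents that add atoms: none
Why: Grignard 1,2-addition to the aldehyde is far faster at −78 °C than attack on the aryl sulfonate, and the racemic carbinol centre is removed in step 6.

Step 6
Reactants: 8 4-(1-hydroxyprop-2-en-1-yl)-2-methoxyphenyl 4-methylbenzenesulfonate
Product: 9 2-methoxy-4-(prop-2-enoyl)phenyl 4-methylbenzenesulfonate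
Conditions: activated MnO2 (15 equiv), CH2Cl2, rt; filtered and used at once as a cold THF solution
Reagents that add atoms: none
Why: MnO2 oxidation of the doubly activated (allylic and benzylic) alcohol gives the aryl vinyl ketone under neutral heterogeneous conditions that spare the polymerisation-prone enone.

Step 7
Reactants: 6 [(2S,3S)-3-[3-methoxy-4-(tosyloxy)phenyl]oxiran-2-yl]methanol; 9 2-methoxy-4-(prop-2-enoyl)phenyl 4-methylbenzenesulfonate
Product: 11 (8R,8′R,7′R)-ketol trans-3-aroyl-4-[(R)-aryl(hydroxy)methyl]tetrahydrofuran (aryl = Ar), via keto ether 10 (not isolated)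
Conditions: NaH (0.1 equiv), THF, −20 °C, 9 (1.05 equiv) added over 1 h; then NaN(SiMe3)2 (1.1 equiv), −78 to 0 °C; NH4Cl (aq) at −20 °C
Reagents that add atoms: none
Why: Proposed new method: the catalytic sodium alkoxide of 6 adds to the β-carbon C9 of 9 (oxa-Michael, with unreacted 6 as proton relay) to give ether 10, whose only possible enolate (C8) then attacks the proximal epoxide carbon C8′ from the rear, leaving the epoxide oxygen on C7′ as the free carbinol. The closest known reactions are base-catalysed additions of alcohols to vinyl ketones, intramolecular alkylation of ketone enolates by epoxides, and the C-2 opening of 3-arylglycidols by nucleophiles tethered through O-1 (carbamate and imidate nitrogen); their combination on one substrate has not been shown. The tetrahydrofuran closes in the 5-exo-tet mode with the enolate double bond outside the forming ring. C8′ is set by stereospecific inversion of the Sharpless-derived centre and C7′ is untouched; C8 is set in the staggered ring-closing transition state that keeps the enolate and the epoxide-bearing branch apart, and trans is also the more stable arrangement if the centre equilibrates through the enolate. The step needs 5-exo attack at C8′ to beat 6-endo attack at the benzylic C7′, and needs the β-alkoxy enolate to cyclise faster than it reverts and oligomerises; the three-atom tether, the electron-poor sulfonyloxy aryl ring, the weakly Lewis acidic sodium counter-ion and the consumption of 9 before stoichiometric base is added are meant to secure this. The quench is cold and early so that the product alkoxide cannot re-enolise C8.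

Step 8
Reactants: 11 (8R,8′R,7′R)-ketol
Product: 12 (7S,8R,8′R,7′R)-diol bis-tosylate, trans-3-[(S)-aryl(hydroxy)methyl]-4-[(R)-aryl(hydroxy)methyl]tetrahydrofuran (aryl = Ar)
Conditions: LiBH(s-Bu)3 (2.5 equiv), THF, −78 °C; NH4Cl (aq)
Reagents that add atoms: none
Why: Felkin–Anh controlled reduction, in which the bulky borohydride should attack the C7 carbonyl anti to the branched ring carbon C8′ and past C8–H to give 7S from 8R, while the C7′ hydroxyl is capped in situ as its alkoxytrialkylborate and the low temperature keeps C8 from epimerising.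

Step 9
Reactants: 12 (7S,8R,8′R,7′R)-diol bis-tosylate
Product: 13 target, (7S,8R,8′R,7′R)-4,4′-dihydroxy-3,3′-dimethoxy-9,9′-epoxylignane-7,7′-diol
Conditions: KOH (10 equiv), MeOH/H2O 4:1, 60 °C, argon; NH4Cl (aq) to pH 7
Reagents that add atoms: none
Why: Hydroxide attacks the sulfonyl sulfur of each aryl tosylate (sulfonate ester hydrolysis with S–O cleavage), so none of the four stereocentres, none of which is α to a carbonyl group, should be touched, and neutral work-up avoids acid ionisation of the p-hydroxybenzylic alcohols.

**Compound list**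
1 | vanillin | COc1cc(C=O)ccc1O | starting material
2 | 4-formyl-2-methoxyphenyl 4-methylbenzenesulfonate | COc1cc(C=O)ccc1OS(=O)(=O)c1ccc(C)cc1 | intermediate
3 | triethyl phosphonoacetate | CCOC(=O)CP(=O)(OCC)OCC | starting material
4 | ethyl (E)-3-[3-methoxy-4-(tosyloxy)phenyl]prop-2-enoate | CCOC(=O)/C=C/c1ccc(OS(=O)(=O)c2ccc(C)cc2)c(OC)c1 | intermediate
5 | (E)-3-[3-methoxy-4-(tosyloxy)phenyl]prop-2-en-1-ol | OC/C=C/c1ccc(OS(=O)(=O)c2ccc(C)cc2)c(OC)c1 | intermediate
6 | [(2S,3S)-3-[3-methoxy-4-(tosyloxy)phenyl]oxiran-2-yl]methanol | OC[C@@H]1O[C@H]1c1ccc(OS(=O)(=O)c2ccc(C)cc2)c(OC)c1 | intermediate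
7 | vinylmagnesium bromide | C=C[Mg]Br | starting material
8 | 4-(1-hydroxyprop-2-en-1-yl)-2-methoxyphenyl 4-methylbenzenesulfonate (racemic) | C=CC(O)c1ccc(OS(=O)(=O)c2ccc(C)cc2)c(OC)c1 | intermediate
9 | 2-methoxy-4-(prop-2-enoyl)phenyl 4-methylbenzenesulfonate | C=CC(=O)c1ccc(OS(=O)(=O)c2ccc(C)cc2)c(OC)c1 | intermediate
10 | keto ether, 3-{[(2S,3S)-3-aryloxiran-2-yl]methoxy}-1-arylpropan-1-one (aryl = Ar; formed in the flask in step 7) | COc1cc(C(=O)CCOC[C@@H]2O[C@H]2c2ccc(OS(=O)(=O)c3ccc(C)cc3)c(OC)c2)ccc1OS(=O)(=O)c1ccc(C)cc1 | intermediate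
11 | (8R,8′R,7′R)-ketol, trans-3-aroyl-4-[(R)-aryl(hydroxy)methyl]tetrahydrofuran (aryl = Ar) | COc1cc(C(=O)[C@H]2COC[C@@H]2[C@@H](O)c2ccc(OS(=O)(=O)c3ccc(C)cc3)c(OC)c2)ccc1OS(=O)(=O)c1ccc(C)cc1 | intermediate
12 | (7S,8R,8′R,7′R)-diol bis-tosylate | COc1cc([C@@H](O)[C@H]2COC[C@@H]2[C@@H](O)c2ccc(OS(=O)(=O)c3ccc(C)cc3)c(OC)c2)ccc1OS(=O)(=O)c1ccc(C)cc1 | intermediate
13 | (7S,8R,8′R,7′R)-4,4′-dihydroxy-3,3′-dimethoxy-9,9′-epoxylignane-7,7′-diol | COc1cc([C@@H](O)[C@H]2COC[C@@H]2[C@@H](O)c2ccc(O)c(OC)c2)ccc1O | target

**Step count:** 9 steps in total; longest linear sequence 7 steps (steps 1, 2, 3, 4, 7, 8, 9).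

**Steps most likely to fail**

1. Step 7 (proposed new method). The β-alkoxy enolate may revert to alkoxide and enone and be drained by enone oligomerisation before the slow epoxide opening, or the planar enolate may close on the benzylic carbon C7′ to a six-membered ring instead of on C8′. The fallback sets out from 6 and comes back at 11, using known reactions with a sulfonyl carbanion as the carbon nucleophile and attaching the aroyl group afterwards. Base-catalysed addition of 6 to phenyl vinyl sulfone (KOt-Bu cat., THF, 0 °C) should give the stable 2-(phenylsulfonyl)ethyl glycidyl ether F1. LiN(i-Pr)2 at −78 °C then gives the α-sulfonyl carbanion, which is not planar like an enolate and should alkylate itself with the tethered epoxide in the exo mode (epoxy sulfone cyclisation) to the 3-(phenylsulfonyl)tetrahydrofuran carbinol F2. Its dianion (LiN(i-Pr)2, 2.2 equiv) is C-acylated with methyl 3-methoxy-4-(tosyloxy)benzoate F3 (from methyl vanillate and TsCl) to the α-sulfonyl ketone F4. SmI2 in THF/MeOH at −78 °C removes the sulfone, and protonation of the resulting enolate should give the trans ketol 11.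

2. Step 8. Hydride may be delivered to the wrong face if the C7′ alkoxide chelates the carbonyl and turns the C8′ branch inward, and the basic medium may epimerise C8, after which the cis isomer closes to a hemiketal. The fallback sets out from 11 and comes back at 12. The C7′ hydroxyl is masked as the triethylsilyl ether F5 (Et3SiCl, imidazole, DMF). The ketone is then reduced under reagent control with the Me-CBS oxazaborolidine [1-methyl-3,3-diphenyltetrahydro-1H,3H-pyrrolo[1,2-c][1,3,2]oxazaborole] and BH3·SMe2 (the catalyst enantiomer being chosen for 7S), where the aryl group acts as the large substituent and the catalyst preference matches the Felkin–Anh preference, to give the 7S silyl ether alcohol F6. Methanolysis of the silyl ether (pyridinium p-toluenesulfonate, MeOH) returns 12.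

3. Step 9. In hot alkali the freed p-hydroxybenzylic alcohols may lose hydroxide to quinone methides, which would scramble C7 and C7′ or be captured by methoxide. The fallback sets out from 12 and comes back at 13. The S–O bonds are cut by electron transfer instead of hydrolysis, with SmI2, Et3N and H2O in THF at rt, a reductive cleavage of arenesulfonate esters that runs near neutrality and without heating. It makes no new compound (F0).

**Further compounds**
F1 | step 7 | (2S,3S)-2-aryl-3-{[2-(phenylsulfonyl)ethoxy]methyl}oxirane (aryl = Ar) | O=S(=O)(CCOC[C@@H]1O[C@H]1c1ccc(OS(=O)(=O)c2ccc(C)cc2)c(OC)c1)c1ccccc1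
F2 | step 7 | (R)-aryl[(3R)-4-(phenylsulfonyl)tetrahydrofuran-3-yl]methanol (aryl = Ar; sulfonyl-bearing carbon not defined) | O=S(=O)(c1ccccc1)C1COC[C@@H]1[C@@H](O)c1ccc(OS(=O)(=O)c2ccc(C)cc2)c(OC)c1
F3 | step 7 | methyl 3-methoxy-4-(tosyloxy)benzoate | COC(=O)c1ccc(OS(=O)(=O)c2ccc(C)cc2)c(OC)c1
F4 | step 7 | 3-aroyl-3-(phenylsulfonyl)-4-[(R)-aryl(hydroxy)methyl]tetrahydrofuran (aryl = Ar; quaternary carbon not defined) | COc1cc(C(=O)C2(S(=O)(=O)c3ccccc3)COC[C@@H]2[C@@H](O)c2ccc(OS(=O)(=O)c3ccc(C)cc3)c(OC)c2)ccc1OS(=O)(=O)c1ccc(C)cc1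
F5 | step 8 | (8R,8′R,7′R)-ketol 7′-O-triethylsilyl ether | COc1cc(C(=O)[C@H]2COC[C@@H]2[C@@H](O[Si](CC)(CC)CC)c2ccc(OS(=O)(=O)c3ccc(C)cc3)c(OC)c2)ccc1OS(=O)(=O)c1ccc(C)cc1
F6 | step 8 | (7S,8R,8′R,7′R)-diol bis-tosylate 7′-O-triethylsilyl ether | COc1cc([C@@H](O)[C@H]2COC[C@@H]2[C@@H](O[Si](CC)(CC)CC)c2ccc(OS(=O)(=O)c3ccc(C)cc3)c(OC)c2)ccc1OS(=O)(=O)c1ccc(C)cc1
F0 | step 9 | none | none
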